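The earlier runs and the new flask were computed with constants of no real substance, noise included.

How much of the solid X is left over at the end of a flask, and does that leftover bear on cJ?

| flask | E | X | remark | time |
|---|---|---|---|---|
| grey | 0.40 M | 0.96 M | run made earlier |  |
| teal | 0.40 M | 2.4 M | run made earlier |  |
| ash | 0.40 M | 0.800 M |  | 3.0 d |
| larch | 0.40 M | 1.20 M |  | 3.0 d |
| maple | 0.40 M | 2.00 M |  | 3.0 d |

| run | time / d | J / % | Z / % |
|---|---|---|---|
| grey | 0.250 | 5.2 | 1.1 |
| grey | 0.417 | 6.1 | 2.9 |
| grey | 0.625 | 6.1 | 3.7 |
| grey | 1.04 | 6.0 | 8.2 |
| grey | 1.67 | 3.4 | 15.9 |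
| grey | 3.00 | 3.2 | 30.9 |
| teal | 0.500 | 5.0 | 1.8 |
| teal | 1.04 | 5.3 | 7.0 |
| teal | 1.67 | 5.6 | 15.5 |
| teal | 2.08 | 2.4 | 19.6 |
| teal | 2.50 | 4.1 | 22.7 |
| teal | 3.00 | 2.8 | 28.9 |

(standard deviation of a reading: 1 percentage point)

- X is a solid; its amount is given per volume of the solution
- the numbers in the tables scatter by 1 percentage point (one standard deviation)
- at the start none of X is in solution
- "hardly changes" means that all values lie within two and a half points (for a concentration: within two and a half percent of the largest)

- [J] at the end for ash, larch, maple, in this order
- the shape of the row from first to last (rises all the way / falls, then rises / falls all the way / hardly changes / rises, then falls)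

Does the amount of solid show in the earlier runs? Not clearly. At 3.00 d grey reads Z 30.9 % and teal 28.9 %, a gap of 2 percentage points at a scatter of 1 point per reading, although teal holds 2.50 times the X of grey.

But ash has less X than either run, so what entitles you to go below grey? A reckoning of the demand on the solid. I assume one X per Z and take grey's reading for ash, which gives 15.4 %: this is the draw on the charge, cZ at the end over the X charged.

Isn't that too kind? Dissolved X is not read, so the draw counts the X in Z and leaves out the X in solution. Yet if every E charged became Z, ash would still put just half of its X into Z, so on my assumption X is not the limiting reagent in ash.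

And cJ? I expect one value along the row. The two readings at 3.00 d, 3.2 % and 2.8 %, taken on the E charged, average to 0.0120 M, a reading with their scatter.

The forecast, a little higher than my figure, gives 0.013 M, 0.013 M and 0.013 M, shape hardly changes, and says of two of these flasks: “Larch and maple lie within the tested range, so they should behave the same.”

The simulation gives 0.0114 M, 0.0114 M and 0.0114 M, shape hardly changes.

    E → J (k = 1.90 × 10⁻⁴ /min)
    Q + J → Z (k = 0.0310 /M/min)
    2 J → G (k = 0.0320 /M/min)
    X ⇌ Q, rate k4*(cs4 - [Q]) while solid is left; crystals form when [Q] > cs4 (solubility = 0.240 M, k = 2.40 × 10⁻⁴ /min)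

In ash the draw of 15.4 % plus cQ over the charge, 9.84 %, stands beside 24.5 % of X gone at 3.00 d; in maple the draw scaled to its charge, 6.18 %, plus 3.94 % stands beside 9.80 % gone. In ash at 3.00 d J has a half-life of 0.20 d by the step from Q + J to Z, short against 3.0 d, and its making runs at 0.924 of its using up, each step taken net. At that time cQ reads 0.0787 M, 0.0787 M and 0.0787 M in ash, larch and maple, lower than the solubility of 0.24 M.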